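**Retrosynthetic overview**

1. Lactone ring (the only non-aromatic ring): bought intact with its stereocentre as (R)-3-hydroxy-γ-butyrolactone 1; no ring is formed in the route.
2. C3–CH2Ar bond: 1 plus benzyl bromide 2, through dianion 3, gives trans hydroxy lactone 4 (the bought C4–O stereocentre sets C3).
3. C4–C7 bond (key disconnection): the C4–OH of 4 is exchanged for an aroyl group under blue light, using benzoxazolium salt 5 and acid chloride 6 through adduct 7, to give trans keto lactone 8 (C3 re-sets C4).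
4. C7–OH: substrate-controlled hydride reduction of 8 gives 9 (C4 sets C7); debenzylation gives target 10.

Assumption: 2, 5 and 6 are taken as catalogue compounds (each is otherwise one routine step from a common commercial precursor).

Abbreviations: ppy = 2-phenylpyridinato; dtbbpy = 4,4'-di-tert-butyl-2,2'-bipyridine; DMPU = N,N'-dimethylpropyleneurea; DMA = N,N-dimethylacetamide; MTBE = methyl tert-butyl ether.

**Step 1**
Reactants: 1 (R)-3-hydroxy-γ-butyrolactone; 2 4-(benzyloxy)-3-methoxybenzyl bromide
Product: 4 (3R,4R)-3-{[4-(benzyloxy)-3-methoxyphenyl]methyl}-4-hydroxyoxolan-2-one, via dilithium alkoxide enolate 3 (not isolated)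
Conditions: LiN(iPr)2 (2.2 equiv), THF, −78 °C, 1 h; then 2 (1.05 equiv), DMPU, −78 → −40 °C; AcOH
Reagents that add atoms: none
Why: Fráter–Seebach-type alkylation of a β-hydroxy lactone dianion: the lithium alkoxide at C4 shields its own face of the planar enolate, so 2 adds anti to it and C3 is set trans (3R) by the bought C4 stereocentre, while the dianion does not eliminate because oxide is no leaving group.

**Step 2**
Reactants: 4 (3R,4R)-3-{[4-(benzyloxy)-3-methoxyphenyl]methyl}-4-hydroxyoxolan-2-one; 5 5,7-di-tert-butyl-3-phenyl-1,3-benzoxazol-3-ium tetrafluoroborate; 6 4-(benzyloxy)-3-methoxybenzoyl chloride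
Product: 8 (3R,4R)-4-[4-(benzyloxy)-3-methoxybenzoyl]-3-{[4-(benzyloxy)-3-methoxyphenyl]methyl}oxolan-2-one, via benzoxazoline alkoxy adduct 7 (not isolated)
Conditions: 5 (1.1 equiv), pyridine (1.1 equiv), MTBE, rt, 20 min, filter; then 6 (1.5 equiv), [Ir(ppy)2(dtbbpy)]PF6 (1 mol%), NiBr2(dtbbpy) (10 mol%), 2,6-lutidine (2 equiv), DMA/MTBE, 450 nm LEDs, 25 °C
Reagents that add atoms: none
Why: Proposed new method: nickel/photoredox deoxygenative acylation of a secondary alcohol. The excited iridium photocatalyst oxidises the N-aryl aminal nitrogen of 7, 2,6-lutidine removes the acidified aminal C–H, and β-scission (driven by formation of the benzoxazolone C=O) releases the C4 radical. This radical is captured by the aroyl–nickel chloride formed by oxidative addition of 6 to zerovalent nickel, and reductive elimination from trivalent nickel forms the C4–C7 bond on the ring face anti to the C3 substituent (any cis isomer equilibrates to trans through the ketone enol), so C4 is rebuilt as R under control of C3, which lutidine is too weak to epimerise. The closest known reactions are the nickel/photoredox deoxygenative arylation of benzoxazolium-activated alcohols with aryl halides and the nickel/photoredox acylation of secondary alkyltrifluoroborates with acyl chlorides (2,6-lutidine replaces the nucleophilic amine base of the arylation precedent to avoid acylammonium chemistry).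

**Step 3**
Reactants: 8 (3R,4R)-4-[4-(benzyloxy)-3-methoxybenzoyl]-3-{[4-(benzyloxy)-3-methoxyphenyl]methyl}oxolan-2-one
Product: 9 (3R,4R)-4-{(S)-[4-(benzyloxy)-3-methoxyphenyl](hydroxy)methyl}-3-{[4-(benzyloxy)-3-methoxyphenyl]methyl}oxolan-2-one
Conditions: Li[HB(sec-Bu)3] (1.2 equiv), THF, −78 °C; AcOH, −78 °C
Reagents that add atoms: none
Why: Felkin–Anh-controlled hydride addition: with the branched ring carbon C3 anti to the incoming bulky hydride and the CH2O carbon C5 flanking the carbonyl oxygen, attack past the C4–H gives the 7S carbinol, and the cold acidic quench prevents the C7 alkoxide from attacking the lactone.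

**Step 4**
Reactants: 9 (3R,4R)-4-{(S)-[4-(benzyloxy)-3-methoxyphenyl](hydroxy)methyl}-3-{[4-(benzyloxy)-3-methoxyphenyl]methyl}oxolan-2-one
Product: 10 (3R,4R)-4-[(S)-hydroxy(4-hydroxy-3-methoxyphenyl)methyl]-3-[(4-hydroxy-3-methoxyphenyl)methyl]oxolan-2-one
Conditions: H2 (1 atm), 10% Pd/C, EtOAc, rt, stopped at full conversion
Reagents that add atoms: none
Why: Catalytic hydrogenolysis cleaves the two aryl benzyl ethers much faster than the secondary benzylic C–OH bond under neutral conditions (the standard end-game for α-hydroxy lignin model compounds), and no stereocentre is touched.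

**Compound list**

1 | (4R)-4-hydroxyoxolan-2-one [(R)-3-hydroxy-γ-butyrolactone] | O=C1C[C@@H](O)CO1 | starting material
2 | 1-(benzyloxy)-4-(bromomethyl)-2-methoxybenzene [4-(benzyloxy)-3-methoxybenzyl bromide] | COc1cc(CBr)ccc1OCc1ccccc1 | starting material
3 | dilithium (3R)-2,3-dihydrofuran-3,5-bis(olate) (alkoxide enolate dianion of 1) | [Li+].[Li+].[O-]C1=C[C@@H]([O-])CO1 | intermediate
4 | (3R,4R)-3-{[4-(benzyloxy)-3-methoxyphenyl]methyl}-4-hydroxyoxolan-2-one (trans) | COc1cc(C[C@H]2C(=O)OC[C@@H]2O)ccc1OCc1ccccc1 | intermediate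
5 | 5,7-di-tert-butyl-3-phenyl-1,3-benzoxazol-3-ium tetrafluoroborate | CC(C)(C)c1cc(C(C)(C)C)c2oc[n+](-c3ccccc3)c2c1.F[B-](F)(F)F | starting material
6 | 4-(benzyloxy)-3-methoxybenzoyl chloride | COc1cc(C(=O)Cl)ccc1OCc1ccccc1 | starting material
7 | (3R,4R)-3-{[4-(benzyloxy)-3-methoxyphenyl]methyl}-4-[(5,7-di-tert-butyl-3-phenyl-2,3-dihydro-1,3-benzoxazol-2-yl)oxy]oxolan-2-one (both epimers at the aminal carbon) | COc1cc(C[C@H]2C(=O)OC[C@@H]2OC3Oc4c(C(C)(C)C)cc(C(C)(C)C)cc4N3c5ccccc5)ccc1OCc1ccccc1 | intermediate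
8 | (3R,4R)-4-[4-(benzyloxy)-3-methoxybenzoyl]-3-{[4-(benzyloxy)-3-methoxyphenyl]methyl}oxolan-2-one (trans; 7-oxomatairesinol dibenzyl ether) | COc1cc(C[C@H]2C(=O)OC[C@@H]2C(=O)c2ccc(OCc3ccccc3)c(OC)c2)ccc1OCc1ccccc1 | intermediate
9 | (3R,4R)-4-{(S)-[4-(benzyloxy)-3-methoxyphenyl](hydroxy)methyl}-3-{[4-(benzyloxy)-3-methoxyphenyl]methyl}oxolan-2-one | COc1cc(C[C@H]2C(=O)OC[C@@H]2[C@H](O)c2ccc(OCc3ccccc3)c(OC)c2)ccc1OCc1ccccc1 | intermediate
10 | (3R,4R)-4-[(S)-hydroxy(4-hydroxy-3-methoxyphenyl)methyl]-3-[(4-hydroxy-3-methoxyphenyl)methyl]oxolan-2-one (CNP0187590.1) | COc1cc(C[C@H]2C(=O)OC[C@@H]2[C@H](O)c2ccc(O)c(OC)c2)ccc1O | target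

**Step count and risks**

Total steps: 4. Longest linear sequence: 4 (1 → 4 → 8 → 9 → 10).

The three steps most likely to fail:

Step 2 (the proposed new transformation). The merger of benzoxazolium alcohol activation with acyl–nickel capture is untested. The acid chloride may attack adduct 7, lutidine may be too weak a base for the radical-forming deprotonation, and the C4–nickel species may lose a β-hydrogen to give the butenolide. Fallback with known chemistry, setting out from 4: Appel iodination (I2, PPh3, imidazole, CH2Cl2, 0 °C) gives, with inversion, the cis iodide (3S,4S)-3-{[4-(benzyloxy)-3-methoxyphenyl]methyl}-4-iodooxolan-2-one F1. Nickel-catalysed reductive cross-electrophile coupling of F1 with acid chloride 6 (NiCl2(DME), dtbbpy, Mn, DMA, rt) also passes through the C4 radical and so again gives the trans ketone; the fallback comes back to the route at 8.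

Step 3. The Felkin–Anh preference of a ketone on a five-membered ring may be modest or even reversed, and a C7 alkoxide can translactonise. Fallback, setting out from 8: reduce with the hydride that gives most of the other epimer (for example NaBH4, MeOH/THF, −20 °C) and isolate (3R,4R)-4-{(R)-[4-(benzyloxy)-3-methoxyphenyl](hydroxy)methyl}-3-{[4-(benzyloxy)-3-methoxyphenyl]methyl}oxolan-2-one F2. Invert C7 by Mitsunobu reaction (4-nitrobenzoic acid, PPh3, DIAD, THF, 0 °C) to (S)-[4-(benzyloxy)-3-methoxyphenyl][(3R,4R)-4-{[4-(benzyloxy)-3-methoxyphenyl]methyl}-5-oxooxolan-3-yl]methyl 4-nitrobenzoate F3, then remove the ester briefly with K2CO3 in MeOH at 0 °C; the fallback comes back to the route at 9.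

Step 4. Once the phenols are free, the p-hydroxybenzylic C7–OH may be hydrogenolysed to matairesinol. Fallback, setting out from 8: debenzylate before the carbinol exists (H2, 10% Pd/C, EtOAc, rt; the electron-rich aryl ketone is inert under these conditions) to (3R,4R)-4-(4-hydroxy-3-methoxybenzoyl)-3-[(4-hydroxy-3-methoxyphenyl)methyl]oxolan-2-one F4. Then reduce the ketone with Li[HB(sec-Bu)3] (3.5 equiv, two being consumed by the phenols; THF, −78 → −40 °C; AcOH); this by-passes 9 and comes back to the route at 10.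

**Further compounds**

F1 | step 2 | (3S,4S)-3-{[4-(benzyloxy)-3-methoxyphenyl]methyl}-4-iodooxolan-2-one (cis) | COc1cc(C[C@H]2C(=O)OC[C@H]2I)ccc1OCc1ccccc1
F2 | step 3 | (3R,4R)-4-{(R)-[4-(benzyloxy)-3-methoxyphenyl](hydroxy)methyl}-3-{[4-(benzyloxy)-3-methoxyphenyl]methyl}oxolan-2-one | COc1cc(C[C@H]2C(=O)OC[C@@H]2[C@@H](O)c2ccc(OCc3ccccc3)c(OC)c2)ccc1OCc1ccccc1
F3 | step 3 | (S)-[4-(benzyloxy)-3-methoxyphenyl][(3R,4R)-4-{[4-(benzyloxy)-3-methoxyphenyl]methyl}-5-oxooxolan-3-yl]methyl 4-nitrobenzoate | COc1cc(C[C@H]2C(=O)OC[C@@H]2[C@H](OC(=O)c2ccc(cc2)[N+](=O)[O-])c2ccc(OCc3ccccc3)c(OC)c2)ccc1OCc1ccccc1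
F4 | step 4 | (3R,4R)-4-(4-hydroxy-3-methoxybenzoyl)-3-[(4-hydroxy-3-methoxyphenyl)methyl]oxolan-2-one (7-oxomatairesinol) | COc1cc(C[C@H]2C(=O)OC[C@@H]2C(=O)c2ccc(O)c(OC)c2)ccc1O
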